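**Retrosynthetic overview**

1. Isospiculoic acid A ⇐ ring B closed last by a 5-exo acyl radical cyclisation (C2–C1 bond) of a phenyl selenoester arm on C3a onto the propenyl arm on C7a of a ring A acid.
2. Ring A acid ⇐ Ireland–Claisen ring contraction of a δ-lactone whose ring oxygen sits on C7 (C4–C5 formed, C7–O broken). The strategy rests on the C4 carboxyl group of ring A being γ,δ-unsaturated through C5 and the C6=C7 alkene, with C4 and C5 both quaternary.
3. Lactone ⇐ lactonisation of a tertiary C7 alcohol onto a tert-butyl ester; (E,E)-dienyl group from an ethyl alkyne by hydrostannation and Stille coupling; propenyl arm from a lactol by Takai–Utimoto ethylidenation.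
4. C3a, C7a and C7 ⇐ trans Michael addition of a butanoate enolate, then ketone aldol addition of hept-4-yn-3-one, on (R)-5-methyl-5,6-dihydro-2H-pyran-2-one, which carries C3 and comes from methyl (S)-3-hydroxy-2-methylpropanoate.
5. Ring order: auxiliary dihydropyranone (step 4, opened in step 9), δ-lactone (step 13), ring A (step 14), ring B (step 19).

Key step: step 14

Remark: atom labels C1–C3, C3a, C4–C7, C7a are those of the target's hexahydroindenone skeleton; C4 is carried as both epimers from step 5 to step 13, because it becomes planar in step 14.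

**Route**

Step 1
Reactants: 1 methyl (S)-3-hydroxy-2-methylpropanoate
Product: 2 methyl (S)-3-[(tert-butyldimethylsilyl)oxy]-2-methylpropanoate
Conditions: t-BuMe2SiCl, imidazole, CH2Cl2, 0 °C → rt
Reagents that add atoms: tert-butyldimethylsilyl chloride, CC(C)(C)[Si](C)(C)Cl
Why: Silyl ether formation on the primary alcohol with imidazole as base, which does not involve the stereocentre.

Step 2
Reactants: 2 methyl (S)-3-[(tert-butyldimethylsilyl)oxy]-2-methylpropanoate
Product: 3 (S)-3-[(tert-butyldimethylsilyl)oxy]-2-methylpropanal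
Conditions: i-Bu2AlH, CH2Cl2, −78 °C; aq. potassium sodium tartrate
Reagents that add atoms: none
Why: Partial ester reduction with one equivalent of i-Bu2AlH stops at the tetrahedral aluminium hemiacetal at low temperature, which should release the configurationally intact aldehyde on work-up.

Step 3
Reactants: 3 (S)-3-[(tert-butyldimethylsilyl)oxy]-2-methylpropanal; 4 methyl 2-[bis(2,2,2-trifluoroethoxy)phosphoryl]acetate
Product: 6 methyl (R,Z)-5-[(tert-butyldimethylsilyl)oxy]-4-methylpent-2-enoate, via potassium phosphonate anion 5 (not isolated)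
Conditions: 4, KN(SiMe3)2, 18-crown-6, THF, −78 °C; then 3
Reagents that add atoms: none
Why: Still–Gennari variant of the Horner–Wadsworth–Emmons olefination, in which the electron-poor phosphonate makes elimination fast and kinetically (Z)-selective, the geometry needed for ring closure, while the low temperature should keep the α-stereocentre of 3 intact.

Step 4
Reactants: 6 methyl (R,Z)-5-[(tert-butyldimethylsilyl)oxy]-4-methylpent-2-enoate
Product: 7 (R)-5-methyl-5,6-dihydro-2H-pyran-2-one
Conditions: p-TsOH·H2O (cat.), MeOH, rt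
Reagents that add atoms: none
Why: Acid-catalysed methanolysis of the silyl ether frees the primary alcohol, which lactonises onto the cis-disposed ester (intramolecular transesterification) without touching the stereocentre.

Step 5
Reactants: 7 (R)-5-methyl-5,6-dihydro-2H-pyran-2-one; 8 tert-butyl butanoate
Product: 10 tert-butyl 2-[(3R,4S)-3-methyl-6-oxooxan-4-yl]butanoate (both C4 epimers), via lithium ester enolate 9 (not isolated)
Conditions: 8, LiN(i-Pr)2, THF, −78 °C; then 7, −78 → −40 °C; AcOH
Reagents that add atoms: none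
Why: Michael addition of an ester lithium enolate to an α,β-unsaturated δ-lactone, in which the nucleophile should enter the half-chair anti to the neighbouring methyl-bearing carbon (C3) and so set C3a trans to it, while C4 is left uncontrolled on purpose.

Step 6
Reactants: 11 but-1-yne; 12 propanoyl chloride
Product: 13 hept-4-yn-3-one
Conditions: PdCl2(PPh3)2 (cat.), CuI (cat.), Et3N, THF, rt
Reagents that add atoms: none
Why: Acyl Sonogashira coupling of a terminal alkyne with an acid chloride gives the conjugated ynone in one operation.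

Step 7
Reactants: 10 tert-butyl 2-[(3R,4S)-3-methyl-6-oxooxan-4-yl]butanoate (both C4 epimers); 13 hept-4-yn-3-one
Product: 15 tert-butyl 2-[(3R,4S,5R)-5-[(R)-3-hydroxyhept-4-yn-3-yl]-3-methyl-6-oxooxan-4-yl]butanoate, via lithium lactone enolate 14 (not isolated)
Conditions: LiN(i-Pr)2, THF, −78 °C; then 13, −78 °C; AcOH, −78 °C
Reagents that add atoms: none
Why: Aldol addition of a lactone lithium enolate (kinetic deprotonation of the lactone CH2, not the hindered ester CH) to a ketone, in which the enolate should react on the face anti to the C3a substituent (C7a trans) and the closed chair-like six-membered transition state should place the slim alkynyl group in the crowded axial site and ethyl in the equatorial one, which gives the required C7 carbinol configuration.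

Step 8
Reactants: 15 tert-butyl 2-[(3R,4S,5R)-5-[(R)-3-hydroxyhept-4-yn-3-yl]-3-methyl-6-oxooxan-4-yl]butanoate
Product: 16 tert-butyl 2-[(3R,4R,5R)-6-hydroxy-5-[(R)-3-hydroxyhept-4-yn-3-yl]-3-methyloxan-4-yl]butanoate (lactol; both anomers)
Conditions: i-Bu2AlH, CH2Cl2, −78 °C; aq. potassium sodium tartrate
Reagents that add atoms: none
Why: Reduction of a lactone to the lactol with i-Bu2AlH at −78 °C, where the tert-butyl ester should be too hindered to react and the tertiary alcohol only consumes hydride.

Step 9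
Reactants: 16 tert-butyl 2-[(3R,4R,5R)-6-hydroxy-5-[(R)-3-hydroxyhept-4-yn-3-yl]-3-methyloxan-4-yl]butanoate
Product: 17 tert-butyl 2,5-diethyl-5-hydroxy-3-[(R)-1-hydroxypropan-2-yl]-4-[(E)-prop-1-en-1-yl]non-6-ynoate (chain C3/C4/C5 configured as C3a/C7a/C7 of 15)
Conditions: CrCl2, CH3CHI2, THF, rt
Reagents that add atoms: 1,1-diiodoethane, CC(I)I
Why: Takai–Utimoto ethylidenation with the geminal dichromium reagent acts on the open hydroxy aldehyde form of the lactol under non-basic conditions, so the β-hydroxy aldehyde should neither cleave by retro-aldol reaction nor epimerise at C7a, and the reaction is (E)-selective.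

Step 10
Reactants: 17 tert-butyl 2,5-diethyl-5-hydroxy-3-[(R)-1-hydroxypropan-2-yl]-4-[(E)-prop-1-en-1-yl]non-6-ynoate
Product: 18 tert-butyl 3-[(R)-1-[(tert-butyldimethylsilyl)oxy]propan-2-yl]-2,5-diethyl-5-hydroxy-4-[(E)-prop-1-en-1-yl]non-6-ynoate
Conditions: t-BuMe2SiCl, imidazole, CH2Cl2, 0 °C
Reagents that add atoms: tert-butyldimethylsilyl chloride, CC(C)(C)[Si](C)(C)Cl
Why: Selective silylation of the primary hydroxyl group, the tertiary propargylic alcohol being too hindered to react.

Step 11
Reactants: 18 tert-butyl 3-[(R)-1-[(tert-butyldimethylsilyl)oxy]propan-2-yl]-2,5-diethyl-5-hydroxy-4-[(E)-prop-1-en-1-yl]non-6-ynoate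
Product: 19 tert-butyl (E)-3-[(R)-1-[(tert-butyldimethylsilyl)oxy]propan-2-yl]-2,5-diethyl-5-hydroxy-4-[(E)-prop-1-en-1-yl]-7-(tributylstannyl)non-6-enoate
Conditions: Bu3SnH, PdCl2(PPh3)2 (cat.), THF, rt
Reagents that add atoms: tributyltin hydride, CCCC[SnH](CCCC)CCCC
Why: Palladium-catalysed syn-hydrostannation of the internal alkyne, in which tin should go to the alkyne carbon remote from the fully substituted carbinol carbon (C5), which fixes ethyl cis and tin trans to C7.

Step 12
Reactants: 19 tert-butyl (E)-3-[(R)-1-[(tert-butyldimethylsilyl)oxy]propan-2-yl]-2,5-diethyl-5-hydroxy-4-[(E)-prop-1-en-1-yl]-7-(tributylstannyl)non-6-enoate; 20 (E)-(2-bromoethenyl)benzene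
Product: 21 tert-butyl (6E,8E)-3-[(R)-1-[(tert-butyldimethylsilyl)oxy]propan-2-yl]-2,5,7-triethyl-5-hydroxy-9-phenyl-4-[(E)-prop-1-en-1-yl]nona-6,8-dienoate
Conditions: Pd2(dba)3 (cat.), AsPh3, CuI (cat.), N-methylpyrrolidone, 50 °C
Reagents that add atoms: none
Why: Stille cross-coupling proceeds with retention at both alkenyl partners and should give the (E,E)-diene, the copper co-catalyst helping the hindered α-substituted alkenylstannane to transmetalate.

Step 13
Reactants: 21 tert-butyl (6E,8E)-3-[(R)-1-[(tert-butyldimethylsilyl)oxy]propan-2-yl]-2,5,7-triethyl-5-hydroxy-9-phenyl-4-[(E)-prop-1-en-1-yl]nona-6,8-dienoate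
Product: 23 4-[(R)-1-[(tert-butyldimethylsilyl)oxy]propan-2-yl]-3,6-diethyl-6-[(1E,3E)-2-ethyl-4-phenylbuta-1,3-dien-1-yl]-5-[(E)-prop-1-en-1-yl]oxan-2-one (dienyl cis to the C3a side chain and trans to propenyl), via lithium alkoxide 22 (not isolated)
Conditions: LiN(SiMe3)2, THF, 0 °C → rt; H2O
Reagents that add atoms: none
Why: Intramolecular transesterification (lactonisation) in which the tertiary lithium alkoxide attacks the tert-butyl ester in a 6-exo-trig closure helped by the heavily substituted chain, the C7–O bond staying intact so that C7 keeps its configuration, and the lithium counter-ion keeping the 3-oxido-1,5-diene from an anionic oxy-Cope rearrangement.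

Step 14
Reactants: 23 4-[(R)-1-[(tert-butyldimethylsilyl)oxy]propan-2-yl]-3,6-diethyl-6-[(1E,3E)-2-ethyl-4-phenylbuta-1,3-dien-1-yl]-5-[(E)-prop-1-en-1-yl]oxan-2-one
Product: 27 6-[(R)-1-[(tert-butyldimethylsilyl)oxy]propan-2-yl]-1,2,4-triethyl-2-[(E)-2-phenylethenyl]-5-[(E)-prop-1-en-1-yl]cyclohex-3-ene-1-carboxylic acid (ring A acid), via lithium enolate 24 (not isolated), via silyl ketene acetal 25 (not isolated), via trimethylsilyl ester 26 (not isolated)
Conditions: LiN(i-Pr)2, THF, −78 °C; Me3SiCl, Et3N, −78 °C → rt; toluene, 80 °C; H2O, MeOH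
Reagents that add atoms: none
Why: Deprotonation at C4 and O-silylation give the ring-locked trimethylsilyl ketene acetal, which should undergo a [3,3]-sigmatropic shift (Ireland–Claisen rearrangement, of the known kind that contracts alkenyl lactone ketene acetals to cycloalkenecarboxylic acids) forming C4–C5 as C7–O breaks and the alkene moves to C6=C7. Ring A closes as a six-membered carbocycle by this sigmatropic ring contraction through a boat-like, bicyclo[2.2.2]-type array, the only geometry in which the C7 dienyl group reaches C4 while both are tied by the C7a–C3a bridge. C4 is controlled by the C7 carbinol centre, because the new bond must form on the lactone face that carries the dienyl group (cis to the C3a side chain), which leaves the carboxyl group trans to that side chain. C5 is controlled by the (E)-geometry of the trisubstituted alkene, whose ethyl group (cis to C7) ends up cis to the C4 ethyl group and whose styryl group ends up cis to the carboxyl group. The step needs the rearrangement to outrun ionisation of the tertiary dienylic C–O bond and the thermal Cope rearrangement of the C5=C6–C7–C7a–CH=CH diene, which the electron-rich ketene acetal and the moderate temperature should secure. Both C4 epimers converge because C4 becomes planar, and the trans arms on C3a and C7a are kept open because a ring fused there could not follow the eclipsed boat.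

Step 15
Reactants: 27 ring A acid
Product: 28 prop-2-en-1-yl 6-[(R)-1-[(tert-butyldimethylsilyl)oxy]propan-2-yl]-1,2,4-triethyl-2-[(E)-2-phenylethenyl]-5-[(E)-prop-1-en-1-yl]cyclohex-3-ene-1-carboxylate
Conditions: Cs2CO3, allyl bromide, DMF, rt
Reagents that add atoms: allyl bromide, C=CCBr
Why: O-Alkylation of the caesium carboxylate (SN2 at allyl bromide) esterifies the hindered quaternary acid without any attack at its carbonyl group and installs an ester that can later be removed under neutral conditions.

Step 16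
Reactants: 28 allyl ester silyl ether
Product: 29 prop-2-en-1-yl 1,2,4-triethyl-6-[(R)-1-hydroxypropan-2-yl]-2-[(E)-2-phenylethenyl]-5-[(E)-prop-1-en-1-yl]cyclohex-3-ene-1-carboxylate
Conditions: HF·pyridine, pyridine, THF, 0 °C → rt
Reagents that add atoms: none
Why: Fluoride-mediated cleavage of the primary silyl ether with buffered HF·pyridine should leave the allyl ester and all alkenes untouched.

Step 17
Reactants: 29 primary alcohol
Product: 30 (R)-2-[2-[(prop-2-en-1-yloxy)carbonyl]-2,3,5-triethyl-3-[(E)-2-phenylethenyl]-6-[(E)-prop-1-en-1-yl]cyclohex-4-en-1-yl]propanoic acid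
Conditions: TEMPO (cat.), PhI(OAc)2, MeCN/H2O, rt
Reagents that add atoms: water, O
Why: Oxoammonium-mediated oxidation (TEMPO with PhI(OAc)2) takes the primary alcohol through the aldehyde hydrate to the acid in aqueous acetonitrile, conditions that spare the alkenes.

Step 18
Reactants: 30 carboxylic acid
Product: 31 Se-phenyl selenoester of 30 (C2 acyl selenide)
Conditions: PhSeSePh, PBu3, CH2Cl2, rt
Reagents that add atoms: diphenyl diselenide, c1ccccc1[Se][Se]c1ccccc1
Why: Phosphine-mediated selenoesterification through an acyloxyphosphonium salt converts the unhindered acid into the phenyl selenoester, the acyl radical precursor, under neutral conditions.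

Step 19
Reactants: 31 Se-phenyl selenoester
Product: 32 prop-2-en-1-yl ester of isospiculoic acid A
Conditions: Bu3SnH (slow addition), Et3B, air, benzene, rt; then DBU (cat.), CH2Cl2, rt
Reagents that add atoms: none
Why: Abstraction of the phenylseleno group by the tin radical gives an acyl radical that should close 5-exo-trig onto the propenyl group (C2–C1 bond, ring B) faster than it loses CO at room temperature; a chair-like transition state with the ring bonds equatorial places the ethyl-bearing C1 trans to C7, and because C1 and C3 flank the new ketone the base treatment secures the all-trans arrangement, which should be the more stable one.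

Step 20
Reactants: 32 prop-2-en-1-yl ester of isospiculoic acid A
Product: 33 isospiculoic acid A
Conditions: Pd(PPh3)4 (cat.), morpholine, THF, rt
Reagents that add atoms: none
Why: Palladium-catalysed allyl transfer (π-allyl formation and capture by morpholine) frees the hindered acid under neutral conditions that should not hydrolyse or epimerise anything else.

**Compound list**

1 | methyl (S)-3-hydroxy-2-methylpropanoate | COC(=O)[C@@H](C)CO | starting material
2 | methyl (S)-3-[(tert-butyldimethylsilyl)oxy]-2-methylpropanoate | COC(=O)[C@@H](C)CO[Si](C)(C)C(C)(C)C | intermediate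
3 | (S)-3-[(tert-butyldimethylsilyl)oxy]-2-methylpropanal | O=C[C@@H](C)CO[Si](C)(C)C(C)(C)C | intermediate
4 | methyl 2-[bis(2,2,2-trifluoroethoxy)phosphoryl]acetate | COC(=O)CP(=O)(OCC(F)(F)F)OCC(F)(F)F | starting material
5 | potassium salt of the carbanion of 4 | COC(=O)[CH-]P(=O)(OCC(F)(F)F)OCC(F)(F)F.[K+] | intermediate (not isolated)
6 | methyl (R,Z)-5-[(tert-butyldimethylsilyl)oxy]-4-methylpent-2-enoate | COC(=O)/C=C\[C@@H](C)CO[Si](C)(C)C(C)(C)C | intermediate
7 | (R)-5-methyl-5,6-dihydro-2H-pyran-2-one | O=C1C=C[C@@H](C)CO1 | intermediate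
8 | tert-butyl butanoate | CCCC(=O)OC(C)(C)C | starting material
9 | lithium enolate of tert-butyl butanoate | CCC=C(O[Li])OC(C)(C)C | intermediate (not isolated)
10 | tert-butyl 2-[(3R,4S)-3-methyl-6-oxooxan-4-yl]butanoate (both C4 epimers; ring substituents trans) | O=C1C[C@H](C(CC)C(=O)OC(C)(C)C)[C@@H](C)CO1 | intermediate
11 | but-1-yne | CCC#C | starting material
12 | propanoyl chloride | CCC(=O)Cl | starting material
13 | hept-4-yn-3-one | CCC(=O)C#CCC | intermediate
14 | lithium enolate of lactone 10 | [Li]OC1=C[C@H](C(CC)C(=O)OC(C)(C)C)[C@@H](C)CO1 | intermediate (not isolated)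
15 | tert-butyl 2-[(3R,4S,5R)-5-[(R)-3-hydroxyhept-4-yn-3-yl]-3-methyl-6-oxooxan-4-yl]butanoate (all-trans ring; C4 epimers) | O=C1[C@@H]([C@](O)(CC)C#CCC)[C@H](C(CC)C(=O)OC(C)(C)C)[C@@H](C)CO1 | intermediate
16 | tert-butyl 2-[(3R,4R,5R)-6-hydroxy-5-[(R)-3-hydroxyhept-4-yn-3-yl]-3-methyloxan-4-yl]butanoate (lactol, both anomers) | OC1[C@@H]([C@](O)(CC)C#CCC)[C@H](C(CC)C(=O)OC(C)(C)C)[C@@H](C)CO1 | intermediate
17 | tert-butyl 2,5-diethyl-5-hydroxy-3-[(R)-1-hydroxypropan-2-yl]-4-[(E)-prop-1-en-1-yl]non-6-ynoate (stereocentres as in 15) | C/C=C/[C@@H]([C@](O)(CC)C#CCC)[C@H](C(CC)C(=O)OC(C)(C)C)[C@@H](C)CO | intermediate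
18 | primary tert-butyldimethylsilyl ether of 17 | C/C=C/[C@@H]([C@](O)(CC)C#CCC)[C@H](C(CC)C(=O)OC(C)(C)C)[C@@H](C)CO[Si](C)(C)C(C)(C)C | intermediate
19 | tert-butyl (E)-3-[(R)-1-[(tert-butyldimethylsilyl)oxy]propan-2-yl]-2,5-diethyl-5-hydroxy-4-[(E)-prop-1-en-1-yl]-7-(tributylstannyl)non-6-enoate | C/C=C/[C@@H]([C@](O)(CC)/C=C(CC)/[Sn](CCCC)(CCCC)CCCC)[C@H](C(CC)C(=O)OC(C)(C)C)[C@@H](C)CO[Si](C)(C)C(C)(C)C | intermediate
20 | (E)-(2-bromoethenyl)benzene | Br/C=C/c1ccccc1 | starting material
21 | tert-butyl (6E,8E)-3-[(R)-1-[(tert-butyldimethylsilyl)oxy]propan-2-yl]-2,5,7-triethyl-5-hydroxy-9-phenyl-4-[(E)-prop-1-en-1-yl]nona-6,8-dienoate | C/C=C/[C@@H]([C@](O)(CC)/C=C(CC)/C=C/c1ccccc1)[C@H](C(CC)C(=O)OC(C)(C)C)[C@@H](C)CO[Si](C)(C)C(C)(C)C | intermediate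
22 | lithium alkoxide of 21 | C/C=C/[C@@H]([C@](O[Li])(CC)/C=C(CC)/C=C/c1ccccc1)[C@H](C(CC)C(=O)OC(C)(C)C)[C@@H](C)CO[Si](C)(C)C(C)(C)C | intermediate (not isolated)
23 | 4-[(R)-1-[(tert-butyldimethylsilyl)oxy]propan-2-yl]-3,6-diethyl-6-[(1E,3E)-2-ethyl-4-phenylbuta-1,3-dien-1-yl]-5-[(E)-prop-1-en-1-yl]oxan-2-one (key-step precursor; dienyl cis to the C3a side chain, trans to propenyl; C4 epimers) | CCC1C(=O)O[C@@](CC)(/C=C(CC)/C=C/c2ccccc2)[C@H](/C=C/C)[C@H]1[C@@H](C)CO[Si](C)(C)C(C)(C)C | intermediate
24 | lithium enolate of lactone 23 | CCC1=C(O[Li])O[C@@](CC)(/C=C(CC)/C=C/c2ccccc2)[C@H](/C=C/C)[C@H]1[C@@H](C)CO[Si](C)(C)C(C)(C)C | intermediate (not isolated)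
25 | trimethylsilyl ketene acetal of lactone 23 | CCC1=C(O[Si](C)(C)C)O[C@@](CC)(/C=C(CC)/C=C/c2ccccc2)[C@H](/C=C/C)[C@H]1[C@@H](C)CO[Si](C)(C)C(C)(C)C | intermediate (not isolated)
26 | trimethylsilyl ester of acid 27 | CCC1=C[C@](/C=C/c2ccccc2)(CC)[C@@](CC)(C(=O)O[Si](C)(C)C)[C@H]([C@@H](C)CO[Si](C)(C)C(C)(C)C)[C@H]1/C=C/C | intermediate (not isolated)
27 | 6-[(R)-1-[(tert-butyldimethylsilyl)oxy]propan-2-yl]-1,2,4-triethyl-2-[(E)-2-phenylethenyl]-5-[(E)-prop-1-en-1-yl]cyclohex-3-ene-1-carboxylic acid (key-step product; carboxyl cis to styryl, trans to the C3a side chain) | CCC1=C[C@](/C=C/c2ccccc2)(CC)[C@@](CC)(C(=O)O)[C@H]([C@@H](C)CO[Si](C)(C)C(C)(C)C)[C@H]1/C=C/C | intermediate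
28 | prop-2-en-1-yl ester of 27 | CCC1=C[C@](/C=C/c2ccccc2)(CC)[C@@](CC)(C(=O)OCC=C)[C@H]([C@@H](C)CO[Si](C)(C)C(C)(C)C)[C@H]1/C=C/C | intermediate
29 | prop-2-en-1-yl 1,2,4-triethyl-6-[(R)-1-hydroxypropan-2-yl]-2-[(E)-2-phenylethenyl]-5-[(E)-prop-1-en-1-yl]cyclohex-3-ene-1-carboxylate | CCC1=C[C@](/C=C/c2ccccc2)(CC)[C@@](CC)(C(=O)OCC=C)[C@H]([C@@H](C)CO)[C@H]1/C=C/C | intermediate
30 | (R)-2-[2-[(prop-2-en-1-yloxy)carbonyl]-2,3,5-triethyl-3-[(E)-2-phenylethenyl]-6-[(E)-prop-1-en-1-yl]cyclohex-4-en-1-yl]propanoic acid | CCC1=C[C@](/C=C/c2ccccc2)(CC)[C@@](CC)(C(=O)OCC=C)[C@H]([C@@H](C)C(=O)O)[C@H]1/C=C/C | intermediate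
31 | Se-phenyl selenoester of 30 | CCC1=C[C@](/C=C/c2ccccc2)(CC)[C@@](CC)(C(=O)OCC=C)[C@H]([C@@H](C)C(=O)[Se]c2ccccc2)[C@H]1/C=C/C | intermediate
32 | prop-2-en-1-yl ester of isospiculoic acid A | CCC1=C[C@](/C=C/c2ccccc2)(CC)[C@@](CC)(C(=O)OCC=C)[C@H]2[C@H]1[C@@H](CC)C(=O)[C@@H]2C | intermediate
33 | isospiculoic acid A | CCC1=C[C@](/C=C/c2ccccc2)(CC)[C@@](CC)(C(=O)O)[C@H]2[C@H]1[C@@H](CC)C(=O)[C@@H]2C | target

**Step count**

Total: 20 steps. Longest linear sequence: 19 steps (steps 1–5 and 7–20; step 6 is a one-step branch).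

**The three steps most likely to fail**

Step 14 (ring contraction). The tertiary dienylic C7–O bond may ionise (a phenyl-conjugated pentadienyl cation) or eliminate before the congested boat rearrangement, which has to build two adjacent quaternary carbons, takes place. The fallback keeps the phenyl group out of the pericyclic step and adds it afterwards by a Heck reaction. Setting out from alkenylstannane 19, Stille coupling with vinyl bromide under the conditions of step 12 would give the 2-ethylbuta-1,3-dienyl carbinol F1. LiN(SiMe3)2 in THF would close it to the lactone F2. The same enolisation, silylation and heating as in step 14 would give the C5-vinyl ring A acid F3. Its only monosubstituted alkene would then be arylated with iodobenzene (Pd(OAc)2, Bu4NCl, NaHCO3, DMF, 60 °C) to the (E)-styryl group, which brings the route back to 27.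

Step 7 (ketone aldol). Facial discrimination between ethyl and butynyl at the ketone carbonyl may be poor, giving the wrong or a mixed C7 configuration, and proton transfer from the enolisable ynone to the enolate may compete with addition. The fallback sets C7 by a chelation-controlled Grignard addition instead. Setting out from lactone 10, the same lithium enolate would be added to pent-2-ynal to give the secondary propargylic alcohol F4, whose carbinol configuration does not matter. i-Bu2AlH would give the lactol F5, and MeOH with pyridinium p-toluenesulfonate the methyl acetal F6. Dess–Martin periodinane would give the ynone F7. EtMgBr in CH2Cl2/Et2O at −78 °C, with magnesium bridging the ketone and acetal oxygens, should add on the face anti to C3a and give the tertiary alcohol F8 with the C7 configuration of 15. Aqueous AcOH in THF would hydrolyse the acetal and bring the route back to lactol 16.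

Step 9 (ethylidenation of the lactol). The six-membered lactol may open too slowly, so that the chromium reagent decays before olefination, or the open β-hydroxy aldehyde may cleave by retro-aldol reaction. The fallback makes a true aldehyde first. Setting out from lactone 15, Me3Al with MeNHOMe·HCl in CH2Cl2 would open the ring to the hydroxy Weinreb amide F9. t-BuMe2SiCl and imidazole would silylate its primary alcohol to give the silyl ether F10, and i-Bu2AlH at −78 °C would give the aldehyde F11. The Takai–Utimoto ethylidenation of this free aldehyde (or a Julia–Kocienski olefination) would bring the route back to 18.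

**Further compounds**

F1 | step 14 | tert-butyl (6E)-3-[(R)-1-[(tert-butyldimethylsilyl)oxy]propan-2-yl]-2,5,7-triethyl-5-hydroxy-4-[(E)-prop-1-en-1-yl]nona-6,8-dienoate (stereocentres as in 21) | C/C=C/[C@@H]([C@](O)(CC)/C=C(CC)/C=C)[C@H](C(CC)C(=O)OC(C)(C)C)[C@@H](C)CO[Si](C)(C)C(C)(C)C
F2 | step 14 | 4-[(R)-1-[(tert-butyldimethylsilyl)oxy]propan-2-yl]-3,6-diethyl-6-[(E)-2-ethylbuta-1,3-dien-1-yl]-5-[(E)-prop-1-en-1-yl]oxan-2-one (stereocentres as in 23) | CCC1C(=O)O[C@@](CC)(/C=C(CC)/C=C)[C@H](/C=C/C)[C@H]1[C@@H](C)CO[Si](C)(C)C(C)(C)C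
F3 | step 14 | 6-[(R)-1-[(tert-butyldimethylsilyl)oxy]propan-2-yl]-2-ethenyl-1,2,4-triethyl-5-[(E)-prop-1-en-1-yl]cyclohex-3-ene-1-carboxylic acid (stereocentres as in 27) | CCC1=C[C@](C=C)(CC)[C@@](CC)(C(=O)O)[C@H]([C@@H](C)CO[Si](C)(C)C(C)(C)C)[C@H]1/C=C/C
F4 | step 7 | tert-butyl 2-[(3R,4S,5R)-5-(1-hydroxypent-2-yn-1-yl)-3-methyl-6-oxooxan-4-yl]butanoate (carbinol epimers) | O=C1[C@@H](C(O)C#CCC)[C@H](C(CC)C(=O)OC(C)(C)C)[C@@H](C)CO1
F5 | step 7 | lactol of F4 | OC1[C@@H](C(O)C#CCC)[C@H](C(CC)C(=O)OC(C)(C)C)[C@@H](C)CO1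
F6 | step 7 | methyl acetal of F5 | COC1[C@@H](C(O)C#CCC)[C@H](C(CC)C(=O)OC(C)(C)C)[C@@H](C)CO1
F7 | step 7 | tert-butyl 2-[6-methoxy-3-methyl-5-(pent-2-ynoyl)oxan-4-yl]butanoate (ring stereocentres as in F6) | COC1[C@@H](C(=O)C#CCC)[C@H](C(CC)C(=O)OC(C)(C)C)[C@@H](C)CO1
F8 | step 7 | tert-butyl 2-[5-[(R)-3-hydroxyhept-4-yn-3-yl]-6-methoxy-3-methyloxan-4-yl]butanoate (methyl acetal of 16) | COC1[C@@H]([C@](O)(CC)C#CCC)[C@H](C(CC)C(=O)OC(C)(C)C)[C@@H](C)CO1
F9 | step 9 | hydroxy Weinreb amide from 15 (N-methoxy-N-methyl amide at C1, free primary alcohol at C2) | CON(C)C(=O)[C@@H]([C@](O)(CC)C#CCC)[C@H](C(CC)C(=O)OC(C)(C)C)[C@@H](C)CO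
F10 | step 9 | primary tert-butyldimethylsilyl ether of F9 | CON(C)C(=O)[C@@H]([C@](O)(CC)C#CCC)[C@H](C(CC)C(=O)OC(C)(C)C)[C@@H](C)CO[Si](C)(C)C(C)(C)C
F11 | step 9 | C1 aldehyde from F10 | O=C[C@@H]([C@](O)(CC)C#CCC)[C@H](C(CC)C(=O)OC(C)(C)C)[C@@H](C)CO[Si](C)(C)C(C)(C)C
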